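The ring atoms are numbered O1, C2 (aryl), C3 (CH2OH), C4 (aroyl), C5. The route rests on cutting O1–C5 and C2–C3. It exploits that C3 and C5 are both β to the exocyclic aroyl ketone on C4 of the tetrahydrofuran ring: C5–C4(C=O)–C3 is a 2-acylallyl unit, nucleophilic at C3 as an allylboronate (a polarity-reversed β-carbon) and, after allyl transposition to the C4=C5 enone, electrophilic at C5. One pot joins 3,4-dimethoxybenzaldehyde and a geometrically defined 2-aroylallylboronate: chiral phosphoric acid catalysed allylboration forms C2–C3, base-mediated oxa-Michael addition forms O1–C5 and equilibrates C4. The boronate is made in one step from an allene, an aroyl chloride and B2pin2.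

Key step: step 3

Remark: read from the SMILES, the target is (2S,3S,4R) in this ring numbering (aryl and CH2OH cis, aroyl trans to CH2OH); (S)-TRIP is (S)-3,3'-bis(2,4,6-triisopropylphenyl)-1,1'-binaphthyl-2,2'-diyl hydrogen phosphate, and its facial sense is assumed from the usual model for aryl aldehydes.

Step 1
Reactants: 1 tert-butyldimethyl(prop-2-yn-1-yloxy)silane
Product: 2 tert-butyl(buta-2,3-dien-1-yloxy)dimethylsilane
Conditions: (CH2O)n (2.5 equiv), CuI (0.5 equiv), Cy2NH (1.8 equiv), 1,4-dioxane, reflux
Reagents that add atoms: formaldehyde (from paraformaldehyde), C=O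
Why: Crabbé homologation, in which copper-mediated Mannich coupling of the terminal alkyne with formaldehyde and the secondary amine gives a propargylic amine that loses an imine by 1,5-hydride transfer to give the terminal allene, the silyl ether being inert.

Step 2
Reactants: 2 tert-butyl(buta-2,3-dien-1-yloxy)dimethylsilane; 3 3,4,5-trimethoxybenzoyl chloride
Product: 4 (E)-4-(tert-butyldimethylsilyloxy)-2-[(4,4,5,5-tetramethyl-1,3,2-dioxaborolan-2-yl)methyl]-1-(3,4,5-trimethoxyphenyl)but-2-en-1-one (CH2OTBS cis to CH2Bpin)
Conditions: B2pin2 (1.1 equiv), PdCl2(MeCN)2 (5 mol%), toluene, 80 °C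
Reagents that add atoms: bis(pinacolato)diboron, CC1(C)OB(OC1(C)C)B1OC(C)(C)C(C)(C)O1
Why: Palladium-catalysed three-component acylboration of an allene, in which the aroyl chloride adds oxidatively to zerovalent palladium formed in situ, the aroyl group is delivered to the central allene carbon from the face of the terminal C=C remote from the CH2OTBS group (so CH2OTBS ends cis to the CH2–Pd carbon), and boryl transfer to the unsubstituted allyl terminus with reductive elimination should give the (E)-2-aroylallylboronate.

Step 3
Reactants: 4 (E)-2-aroylallylboronate; 5 3,4-dimethoxybenzaldehyde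
Product: 8 [(3R,4S,5S)-4-{[tert-butyl(dimethyl)silyl]oxymethyl}-5-(3,4-dimethoxyphenyl)oxolan-3-yl](3,4,5-trimethoxyphenyl)methanone, via homoallylic pinacol borate 6 (not isolated), via hydroxy enone 7 (not isolated)
Conditions: (S)-TRIP (10 mol%), 4 Å molecular sieves, toluene, 0 → 23 °C; then DBU (0.5 equiv), MeOH (5 equiv), 23 °C, one pot
Reagents that add atoms: none
Why: The phosphoric acid hydrogen-bonds to a boronate oxygen and to the formyl hydrogen of 5, and the allyl group is transferred through a closed six-membered Zimmerman–Traxler chair (C2–C3 bond, with allyl transposition to the C4=C5 methylene ketone as borate 6); methanolysis then frees alcohol 7, whose oxygen adds to C5 of the α-methylene aryl ketone (O1–C5 bond) before the enolate is protonated. The closest known reaction types are the chiral phosphoric acid catalysed allylboration of aromatic aldehydes with γ-substituted pinacol allylboronates and the base-mediated intramolecular oxa-Michael cyclisation of γ-hydroxy α-methylene carbonyl compounds. The only ring closed is the tetrahydrofuran, by a reversible 5-endo-trig oxa-Michael addition that should end at the ether because the competing 5-exo hemiketal cannot react further under base. C2 is set by the catalyst, the (S) acid being chosen so that the Si face of the aldehyde is attacked; C3 is set by the alkene geometry of 4, whose CH2OTBS group cis to CH2Bpin sits pseudoaxial in the chair and should give the syn adduct, that is the 2,3-cis ring. C4 is set by thermodynamic equilibration of its α-proton under DBU, which should place the aroyl group trans to the C3 substituent. The step needs γ-selective allyl transfer (inherent to the cyclic transition state), a negligible uncatalysed background reaction (the acyl group deactivates the boronate at 23 °C) and no acid-induced dehydration of the γ-hydroxy ketone to a furan, which is secured by keeping the oxygen as borate 6 until DBU has neutralised the acid.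

Step 4
Reactants: 8 silyl-protected tetrahydrofuran ketone
Product: 9 [(3R,4S,5S)-5-(3,4-dimethoxyphenyl)-4-(hydroxymethyl)oxolan-3-yl](3,4,5-trimethoxyphenyl)methanone
Conditions: HF·pyridine, pyridine, THF, 0 → 23 °C
Reagents that add atoms: none
Why: Fluoride-mediated desilylation of the primary silyl ether under buffered, weakly acidic conditions, chosen because base could open the β-alkoxy ketone by E1cB elimination and strong acid could ionise the electron-rich benzylic C2–O bond; no stereocentre is touched.

Compound list
1 | tert-butyldimethyl(prop-2-yn-1-yloxy)silane | C#CCO[Si](C)(C)C(C)(C)C | starting material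
2 | tert-butyl(buta-2,3-dien-1-yloxy)dimethylsilane | C=C=CCO[Si](C)(C)C(C)(C)C | intermediate
3 | 3,4,5-trimethoxybenzoyl chloride | COc1cc(C(=O)Cl)cc(OC)c1OC | starting material
4 | (E)-4-(tert-butyldimethylsilyloxy)-2-[(4,4,5,5-tetramethyl-1,3,2-dioxaborolan-2-yl)methyl]-1-(3,4,5-trimethoxyphenyl)but-2-en-1-one | CC1(C)OB(C/C(=C\CO[Si](C)(C)C(C)(C)C)C(=O)c2cc(OC)c(OC)c(OC)c2)OC1(C)C | intermediate
5 | 3,4-dimethoxybenzaldehyde | COc1ccc(C=O)cc1OC | starting material
6 | (3S,4S)-3-[(tert-butyldimethylsilyloxy)methyl]-4-(3,4-dimethoxyphenyl)-2-methylidene-4-[(4,4,5,5-tetramethyl-1,3,2-dioxaborolan-2-yl)oxy]-1-(3,4,5-trimethoxyphenyl)butan-1-one | COc1ccc([C@@H](OB2OC(C)(C)C(C)(C)O2)[C@H](CO[Si](C)(C)C(C)(C)C)C(=C)C(=O)c3cc(OC)c(OC)c(OC)c3)cc1OC | intermediate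
7 | (3S,4S)-3-[(tert-butyldimethylsilyloxy)methyl]-4-(3,4-dimethoxyphenyl)-4-hydroxy-2-methylidene-1-(3,4,5-trimethoxyphenyl)butan-1-one | COc1ccc([C@@H](O)[C@H](CO[Si](C)(C)C(C)(C)C)C(=C)C(=O)c2cc(OC)c(OC)c(OC)c2)cc1OC | intermediate
8 | [(3R,4S,5S)-4-{[tert-butyl(dimethyl)silyl]oxymethyl}-5-(3,4-dimethoxyphenyl)oxolan-3-yl](3,4,5-trimethoxyphenyl)methanone (aryl and CH2OTBS cis, aroyl trans to CH2OTBS) | COc1ccc([C@H]2OC[C@H](C(=O)c3cc(OC)c(OC)c(OC)c3)[C@H]2CO[Si](C)(C)C(C)(C)C)cc1OC | intermediate
9 | [(3R,4S,5S)-5-(3,4-dimethoxyphenyl)-4-(hydroxymethyl)oxolan-3-yl](3,4,5-trimethoxyphenyl)methanone | COc1ccc([C@H]2OC[C@H](C(=O)c3cc(OC)c(OC)c(OC)c3)[C@H]2CO)cc1OC | target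

Total step count: 4. Longest linear sequence: 4 steps (1 → 2 → 4 → 8 → 9); 3 and 5 enter convergently.

Steps most likely to fail

Step 3. The allyl transfer from the acyl-deactivated boronate 4 to the electron-rich aldehyde 5 may be too slow under the chiral acid, so that conversion stalls or an unselective pathway erodes the facial and syn selectivity. The fallback makes the two bonds in separate operations and sets out from allene 2 and aldehyde 5. A copper-catalysed borylative coupling (CuCl, NaOt-Bu, a chiral bisphosphine, B2pin2, THF) adds a boryl–copper species across the terminal C=C of 2. The resulting (Z)-2-borylallylcopper should add to 5 through a chair transition state and give, after hydrolytic work-up, (1S,2S)-2-[(tert-butyldimethylsilyloxy)methyl]-1-(3,4-dimethoxyphenyl)-3-(4,4,5,5-tetramethyl-1,3,2-dioxaborolan-2-yl)but-3-en-1-ol F1. Carbonylative Suzuki–Miyaura coupling of F1 with 5-iodo-1,2,3-trimethoxybenzene under CO (Pd(PPh3)4, K2CO3) installs the aroyl group and gives hydroxy enone 7, where the route is rejoined; 7 closes to 8 under the DBU treatment of step 3.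

Step 2. β-Elimination of the silyloxy group from the allylpalladium intermediate (to a 2-aroyl-1,3-diene), or syn–anti isomerisation of that intermediate, may lower the yield or scramble the alkene geometry on which the C3 configuration depends. The fallback runs from 3 back to 4. Stille coupling of 3 with tributyl(vinyl)stannane gives 1-(3,4,5-trimethoxyphenyl)prop-2-en-1-one F2. A DABCO-catalysed Morita–Baylis–Hillman reaction with (tert-butyldimethylsilyloxy)acetaldehyde, with slow addition of F2 to limit Rauhut–Currier dimerisation, gives racemic 4-(tert-butyldimethylsilyloxy)-3-hydroxy-2-methylidene-1-(3,4,5-trimethoxyphenyl)butan-1-one F3. Acetylation (Ac2O, DMAP) gives racemic 1-(tert-butyldimethylsilyloxy)-3-methylidene-4-oxo-4-(3,4,5-trimethoxyphenyl)butan-2-yl acetate F4. Palladium-catalysed borylation of F4 with B2pin2 (Pd2(dba)3, DMSO) through the 2-aroylallyl palladium intermediate, with boron delivered to the CH2 terminus, returns 4.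

Step 4. During desilylation the β-alkoxy ketone may open by E1cB elimination and reclose through the freed primary hydroxyl group (transposition of the ring oxygen), or the C2–O bond may ionise and C2 epimerise. The fallback runs from 8 back to 9 and takes the ketone out of play first. NaBH4 reduces 8 to the benzylic alcohol [(3R,4S,5S)-4-{[tert-butyl(dimethyl)silyl]oxymethyl}-5-(3,4-dimethoxyphenyl)oxolan-3-yl](3,4,5-trimethoxyphenyl)methanol F5 (carbinol epimers, immaterial). Tetrabutylammonium fluoride then removes the silyl group without risk of elimination and gives the diol [(3R,4S,5S)-5-(3,4-dimethoxyphenyl)-4-(hydroxymethyl)oxolan-3-yl](3,4,5-trimethoxyphenyl)methanol F6. MnO2 reoxidises only the benzylic alcohol to give 9, with C4 left in its thermodynamic configuration.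

Further compounds
F1 | step 3 | (1S,2S)-2-[(tert-butyldimethylsilyloxy)methyl]-1-(3,4-dimethoxyphenyl)-3-(4,4,5,5-tetramethyl-1,3,2-dioxaborolan-2-yl)but-3-en-1-ol | COc1ccc([C@@H](O)[C@H](CO[Si](C)(C)C(C)(C)C)C(=C)B2OC(C)(C)C(C)(C)O2)cc1OC
F2 | step 2 | 1-(3,4,5-trimethoxyphenyl)prop-2-en-1-one | C=CC(=O)c1cc(OC)c(OC)c(OC)c1
F3 | step 2 | racemic 4-(tert-butyldimethylsilyloxy)-3-hydroxy-2-methylidene-1-(3,4,5-trimethoxyphenyl)butan-1-one | C=C(C(O)CO[Si](C)(C)C(C)(C)C)C(=O)c1cc(OC)c(OC)c(OC)c1
F4 | step 2 | racemic 1-(tert-butyldimethylsilyloxy)-3-methylidene-4-oxo-4-(3,4,5-trimethoxyphenyl)butan-2-yl acetate | C=C(C(OC(C)=O)CO[Si](C)(C)C(C)(C)C)C(=O)c1cc(OC)c(OC)c(OC)c1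
F5 | step 4 | [(3R,4S,5S)-4-{[tert-butyl(dimethyl)silyl]oxymethyl}-5-(3,4-dimethoxyphenyl)oxolan-3-yl](3,4,5-trimethoxyphenyl)methanol, carbinol epimers | COc1ccc([C@H]2OC[C@H](C(O)c3cc(OC)c(OC)c(OC)c3)[C@H]2CO[Si](C)(C)C(C)(C)C)cc1OC
F6 | step 4 | [(3R,4S,5S)-5-(3,4-dimethoxyphenyl)-4-(hydroxymethyl)oxolan-3-yl](3,4,5-trimethoxyphenyl)methanol, carbinol epimers | COc1ccc([C@H]2OC[C@H](C(O)c3cc(OC)c(OC)c(OC)c3)[C@H]2CO)cc1OC
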